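**Plan**

1. Retrosynthesis: the C3 aldehyde and the 2'-OH are folded back into a six-membered lactone, so the target becomes the half-reduced, ring-opened form of a coumestan (6H-benzofuro[3,2-c]chromen-6-one). The coumestan is then cut at the furan C2–aryl C1' bond and at the lactone C(=O)–O bond, giving a C2-unsubstituted benzofuran-3-carboxylate and a 2-bromophenol of the resorcinol series.
2. Enabling feature: the furan C2–H lies between the ring oxygen O1 and the carbonyl-bearing C3, so it is the most acidic C–H and is ready for carboxylate-assisted palladation. Across the new bond the C3 carbonyl carbon and the 2'-oxygen are 1,6-related, so one operation can form the biaryl bond and close a pyran-2-one ring that stores the aldehyde at the ester level and masks the 2'-phenol.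
3. Forward: the benzene ring is bought as a salicylaldehyde; an aromatic Claisen rearrangement places the C7 side chain between the two oxygens; the furan ring arises by diazoacetate annulation; cross-metathesis turns allyl into prenyl; the key step then adds the resorcinol ring and the temporary pyranone ring together.
4. End game: DIBAL-H opens the pyranone to the C3 aldehyde and the 2'-phenol; the MOM group on the 4'-oxygen is hydrolysed last.
5. Stereochemistry: none has to be set; the target has no stereocentre, no stereogenic axis and no stereogenic alkene.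

Key step: step 6

Remark: the target is achiral (the prenyl alkene carries two identical methyl groups), so "single enantiomer" is read as the one constitution drawn; the two transient sp3 intermediates (hemiacetal and lactol) form without stereocontrol, which does not matter because their stereocentres disappear in the same step.

**Route**

Step 1
Reactants: 1 2-hydroxy-4-methoxybenzaldehyde
Product: 2 4-methoxy-2-(prop-2-en-1-yloxy)benzaldehyde
Conditions: allyl bromide (1.2 equiv), K2CO3 (1.5 equiv), DMF, 50 °C
Reagents that add atoms: allyl bromide, C=CCBr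
Why: Williamson ether synthesis (SN2 of the phenoxide on a primary allylic bromide); the aldehyde is inert to carbonate.

Step 2
Reactants: 2 4-methoxy-2-(prop-2-en-1-yloxy)benzaldehyde
Product: 3 2-hydroxy-4-methoxy-3-(prop-2-en-1-yl)benzaldehyde
Conditions: PhNEt2, 200 °C, N2
Reagents that add atoms: none
Why: Aromatic Claisen rearrangement ([3,3]-sigmatropic shift, then tautomerisation) should deliver the allyl group to C3, the only unsubstituted ortho carbon of the ether, which places the side chain between the phenol oxygen and the methoxy group as the target requires.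

Step 3
Reactants: 3 2-hydroxy-4-methoxy-3-(prop-2-en-1-yl)benzaldehyde
Product: 5 ethyl 6-methoxy-7-(prop-2-en-1-yl)-1-benzofuran-3-carboxylate, via dihydrobenzofuran hemiacetal 4 (not isolated)
Conditions: HBF4·OEt2 (10 mol %), ethyl diazoacetate (1.5 equiv, slow addition), CH2Cl2, rt; then conc. H2SO4 (cat.), 0 °C to rt, 15 min
Reagents that add atoms: ethyl diazoacetate, CCOC(=O)C=[N+]=[N-]
Why: Brønsted-acid-catalysed annulation of a salicylaldehyde with ethyl diazoacetate (addition of the diazo carbon to the aldehyde, 1,2-aryl shift with loss of N2, hemiacetal closure by the phenol, acid dehydration) is an established route to C2-unsubstituted benzofuran-3-carboxylates; the electron-rich aryl group migrates readily and the monosubstituted allyl alkene should tolerate the brief acid exposure.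

Step 4
Reactants: 5 ethyl 6-methoxy-7-(prop-2-en-1-yl)-1-benzofuran-3-carboxylate
Product: 6 ethyl 6-methoxy-7-(3-methylbut-2-en-1-yl)-1-benzofuran-3-carboxylate
Conditions: Grubbs II catalyst (5 mol %), 2-methyl-2-butene/CH2Cl2 (1:1), 40 °C, sealed tube
Reagents that add atoms: 2-methyl-2-butene, CC=C(C)C
Why: Olefin cross-metathesis of a terminal allyl arene with excess 2-methyl-2-butene is the standard allyl-to-prenyl conversion; the aromatic furan C2=C3 bond does not take part and propene escapes.

Step 5
Reactants: 7 4-bromobenzene-1,3-diol (4-bromoresorcinol)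
Product: 8 2-bromo-5-(methoxymethoxy)phenol
Conditions: NaH (2.2 equiv), THF–DMF, 0 °C; MOMCl (1.0 equiv), −20 to 0 °C; aq. NH4Cl
Reagents that add atoms: chloromethyl methyl ether (MOMCl), COCCl
Why: Williamson-type O-alkylation of the dianion, in which the phenoxide para to bromine is the more basic, more nucleophilic and less hindered oxygen (the ortho-bromo phenoxide is stabilised and shielded), so one equivalent of MOMCl should react mainly there.

Step 6
Reactants: 6 ethyl 6-methoxy-7-(3-methylbut-2-en-1-yl)-1-benzofuran-3-carboxylate; 8 2-bromo-5-(methoxymethoxy)phenol (1.3 equiv)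
Product: 10 9-methoxy-3-(methoxymethoxy)-10-(3-methylbut-2-en-1-yl)-6H-[1]benzofuro[3,2-c]chromen-6-one, via biaryl hydroxy ester 9 (not isolated)
Conditions: Pd(OAc)2 (5 mol %), PCy3·HBF4 (10 mol %), PivOH (30 mol %), K2CO3 (3 equiv), DMA, 110 °C; then 1 M HCl work-up
Reagents that add atoms: none
Why: Pd(0)/PCy3 should insert into the C–Br bond of the phenoxide of 8, pivalate-assisted concerted metalation–deprotonation then palladates the C2–H of 6, reductive elimination forms the C2–C1' biaryl bond (9), and the ortho phenoxide attacks the neighbouring C3 ester with loss of ethoxide to give the pyranone ring. The closest known reaction types are the Pd-catalysed direct C2–H arylation of furans and benzofurans carrying a 3-acyl or 3-alkoxycarbonyl group with aryl bromides, and the cross-coupling/lactonisation domino used for benzocoumarins and coumestans. The one ring that closes is the six-membered lactone, formed by 6-exo-trig acyl substitution. No stereocentre is created. The step needs site selectivity for C2 over C4/C5 and chemoselectivity over the prenyl alkene: C2–H is the most acidic C–H of the heteroarene because it lies between O1 and the ester-bearing C3 (itself blocked), the position on the resorcinol ring is fixed by the bromide, and a trisubstituted alkene is a poor Heck acceptor. Should some 9 survive, the acidic work-up is expected to complete the lactonisation.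

Step 7
Reactants: 10 9-methoxy-3-(methoxymethoxy)-10-(3-methylbut-2-en-1-yl)-6H-[1]benzofuro[3,2-c]chromen-6-one
Product: 12 2-[2-hydroxy-4-(methoxymethoxy)phenyl]-6-methoxy-7-(3-methylbut-2-en-1-yl)-1-benzofuran-3-carbaldehyde, via lactol 11 (not isolated)
Conditions: DIBAL-H (1.2 equiv), CH2Cl2, −78 °C; MeOH quench at −78 °C, aq. Rochelle salt
Reagents that add atoms: none
Why: Partial reduction of a lactone with DIBAL-H at −78 °C stops at the tetrahedral aluminium lactolate (as for coumarins and benzo[c]chromenones); on work-up lactol 11 should open to its phenol–aldehyde tautomer, favoured because the aldehyde is a vinylogous formate conjugated with the furan oxygen, and the MOM ether, methyl ether and prenyl alkene are inert to the hydride.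

Step 8
Reactants: 12 2-[2-hydroxy-4-(methoxymethoxy)phenyl]-6-methoxy-7-(3-methylbut-2-en-1-yl)-1-benzofuran-3-carbaldehyde
Product: 13 Erypoegin F, 2-(2,4-dihydroxyphenyl)-6-methoxy-7-(3-methylbut-2-en-1-yl)-1-benzofuran-3-carbaldehyde
Conditions: 3 M aq. HCl/THF (1:2), 50 °C
Reagents that add atoms: none
Why: Acid hydrolysis of the aryl methoxymethyl acetal; the prenyl group is flanked by OMe and the furan oxygen, so no free phenol is positioned for acid-induced chroman formation, and water as cosolvent avoids acetal formation at the aldehyde.

**Compound list**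

1 | 2-hydroxy-4-methoxybenzaldehyde | COc1ccc(C=O)c(O)c1 | starting material
2 | 4-methoxy-2-(prop-2-en-1-yloxy)benzaldehyde | COc1ccc(C=O)c(OCC=C)c1 | intermediate
3 | 2-hydroxy-4-methoxy-3-(prop-2-en-1-yl)benzaldehyde | COc1ccc(C=O)c(O)c1CC=C | intermediate
4 | ethyl 2-hydroxy-6-methoxy-7-(prop-2-en-1-yl)-2,3-dihydro-1-benzofuran-3-carboxylate (transient hemiacetal; mixture of diastereomers) | CCOC(=O)C1C(O)Oc2c(CC=C)c(OC)ccc21 | intermediate
5 | ethyl 6-methoxy-7-(prop-2-en-1-yl)-1-benzofuran-3-carboxylate | CCOC(=O)c1coc2c(CC=C)c(OC)ccc12 | intermediate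
6 | ethyl 6-methoxy-7-(3-methylbut-2-en-1-yl)-1-benzofuran-3-carboxylate | CCOC(=O)c1coc2c(CC=C(C)C)c(OC)ccc12 | intermediate
7 | 4-bromobenzene-1,3-diol (4-bromoresorcinol) | Oc1ccc(Br)c(O)c1 | starting material
8 | 2-bromo-5-(methoxymethoxy)phenol | COCOc1ccc(Br)c(O)c1 | intermediate
9 | ethyl 2-[2-hydroxy-4-(methoxymethoxy)phenyl]-6-methoxy-7-(3-methylbut-2-en-1-yl)-1-benzofuran-3-carboxylate (transient biaryl hydroxy ester) | CCOC(=O)c1c(-c2ccc(OCOC)cc2O)oc2c(CC=C(C)C)c(OC)ccc12 | intermediate
10 | 9-methoxy-3-(methoxymethoxy)-10-(3-methylbut-2-en-1-yl)-6H-[1]benzofuro[3,2-c]chromen-6-one | COc1ccc2c3c(oc2c1CC=C(C)C)-c1ccc(OCOC)cc1OC3=O | intermediate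
11 | 9-methoxy-3-(methoxymethoxy)-10-(3-methylbut-2-en-1-yl)-6H-[1]benzofuro[3,2-c]chromen-6-ol (transient lactol; racemic) | COc1ccc2c3c(oc2c1CC=C(C)C)-c1ccc(OCOC)cc1OC3O | intermediate
12 | 2-[2-hydroxy-4-(methoxymethoxy)phenyl]-6-methoxy-7-(3-methylbut-2-en-1-yl)-1-benzofuran-3-carbaldehyde | COCOc1ccc(-c2oc3c(CC=C(C)C)c(OC)ccc3c2C=O)c(O)c1 | intermediate
13 | Erypoegin F, 2-(2,4-dihydroxyphenyl)-6-methoxy-7-(3-methylbut-2-en-1-yl)-1-benzofuran-3-carbaldehyde | COc1ccc2c(C=O)c(-c3ccc(O)cc3O)oc2c1CC=C(C)C | target

**Summary**

Total step count: 8. Longest linear sequence: 7 steps (steps 1–4 and 6–8, from 1).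

Steps most likely to fail:

1. Step 6. Oxidative addition into the electron-rich bromophenoxide may be slow, protodebromination may compete, and lactonisation may stay incomplete. The fallback uses an ester tether so that the same C2–C1' bond is formed intramolecularly. It sets out from 6: saponification (LiOH, THF/MeOH/H2O) should give 6-methoxy-7-(3-methylbut-2-en-1-yl)-1-benzofuran-3-carboxylic acid F1; esterification with 8 (EDC·HCl, DMAP, CH2Cl2) should give 2-bromo-5-(methoxymethoxy)phenyl 6-methoxy-7-(3-methylbut-2-en-1-yl)-1-benzofuran-3-carboxylate F2; intramolecular Pd-catalysed direct arylation through the tether (Pd(OAc)2, PCy3·HBF4, K2CO3, DMA, 120 °C; six-membered ring closure of a 2-bromoaryl ester) then returns to the route at 10.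

2. Step 5. Site selectivity between the two phenol oxygens may be poor and bis-alkylation may compete. The fallback drops the selective protection. It sets out from 7: MOMCl (2.5 equiv) with i-Pr2NEt in CH2Cl2 should give 1-bromo-2,4-bis(methoxymethoxy)benzene F3; direct C2–H arylation of 6 with F3 under the step 6 catalyst system should give ethyl 2-[2,4-bis(methoxymethoxy)phenyl]-6-methoxy-7-(3-methylbut-2-en-1-yl)-1-benzofuran-3-carboxylate F4; HCl in MeOH/THF at 55 °C should remove both acetals and close the lactone to 3-hydroxy-9-methoxy-10-(3-methylbut-2-en-1-yl)-6H-[1]benzofuro[3,2-c]chromen-6-one F5; DIBAL-H (3.5 equiv, THF, −78 °C, the first equivalent being consumed by the phenol) then comes back to the route at 13.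

3. Step 7. Over-reduction may occur (collapse of the aluminium lactolate with loss of phenoxide and delivery of a second hydride), or conversion may be incomplete. The fallback reduces fully and re-oxidises. It sets out from 10: LiAlH4 (THF, 0 °C) should give 2-[3-(hydroxymethyl)-6-methoxy-7-(3-methylbut-2-en-1-yl)-1-benzofuran-2-yl]-5-(methoxymethoxy)phenol F6; MnO2 (CH2Cl2, rt) should oxidise only the activated benzofuran-3-ylmethanol and returns to the route at 12.

**Further compounds**

F1 | step 6 | 6-methoxy-7-(3-methylbut-2-en-1-yl)-1-benzofuran-3-carboxylic acid | COc1ccc2c(C(=O)O)coc2c1CC=C(C)C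
F2 | step 6 | 2-bromo-5-(methoxymethoxy)phenyl 6-methoxy-7-(3-methylbut-2-en-1-yl)-1-benzofuran-3-carboxylate | COCOc1ccc(Br)c(OC(=O)c2coc3c(CC=C(C)C)c(OC)ccc23)c1
F3 | step 5 | 1-bromo-2,4-bis(methoxymethoxy)benzene | COCOc1ccc(Br)c(OCOC)c1
F4 | step 5 | ethyl 2-[2,4-bis(methoxymethoxy)phenyl]-6-methoxy-7-(3-methylbut-2-en-1-yl)-1-benzofuran-3-carboxylate | CCOC(=O)c1c(-c2ccc(OCOC)cc2OCOC)oc2c(CC=C(C)C)c(OC)ccc12
F5 | step 5 | 3-hydroxy-9-methoxy-10-(3-methylbut-2-en-1-yl)-6H-[1]benzofuro[3,2-c]chromen-6-one | COc1ccc2c3c(oc2c1CC=C(C)C)-c1ccc(O)cc1OC3=O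
F6 | step 7 | 2-[3-(hydroxymethyl)-6-methoxy-7-(3-methylbut-2-en-1-yl)-1-benzofuran-2-yl]-5-(methoxymethoxy)phenol | COCOc1ccc(-c2oc3c(CC=C(C)C)c(OC)ccc3c2CO)c(O)c1
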